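Everything rests on opening ring B of the naphthalene at the C4–C4a bond. Ring B offers the handle: C1 joins two aryl units (fused ring A and the pendant anisyl ring), C2 and C3 are vicinally heteroatom-substituted, and C4 is a bare CH. A diarylmethyl ethynyl ketone therefore already holds C1–C4 in order. An iodonium source makes the catechol-derived ring A add to the terminal alkyne carbon. This single operation closes ring B, aromatises it, and installs oxygen at C2 and iodine at C3. The precursor is a racemic 1,1-diarylbut-3-yn-2-one with benzyl-protected catechol oxygens. Both handles are later exchanged for nitrogen under palladium catalysis.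

Key step: step 4

Remark: racemic 4-methoxymandelic acid is used, because the only stereocentre of the route (the diarylmethine carbon that becomes C1) is erased when ring B aromatises, and the target is achiral.

Step 1
Reactants: 1 rac-4-methoxymandelic acid; 2 1,2-bis(benzyloxy)benzene
Product: 3 rac-2-[3,4-bis(benzyloxy)phenyl]-2-(4-methoxyphenyl)acetic acid
Conditions: BF3·OEt2 (2.5 equiv, promoter), 2 (1.5 equiv), CH2Cl2, 0 °C → rt
Reagents that add atoms: none
Why: Dehydrative Friedel–Crafts alkylation, in which BF3 ionises the benzylic C–OH bond to a cation stabilised by the para-methoxy group and the excess of 2 captures it at C4 (para to one ether oxygen, least hindered), giving the new stereocentre without control (racemic, erased later) under conditions that aryl benzyl ethers tolerate.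

Step 2
Reactants: 3 rac-2-[3,4-bis(benzyloxy)phenyl]-2-(4-methoxyphenyl)acetic acid
Product: 5 rac-2-[3,4-bis(benzyloxy)phenyl]-N-methoxy-2-(4-methoxyphenyl)-N-methylacetamide, via acyl imidazolide 4 (not isolated)
Conditions: CDI, CH2Cl2, rt; then MeNH(OMe)·HCl, rt
Reagents that add atoms: 1,1'-carbonyldiimidazole, O=C(n1ccnc1)n1ccnc1 (imidazolyl group of 4 only); N,O-dimethylhydroxylamine hydrochloride, CNOC.Cl
Why: Weinreb amide synthesis by acyl imidazolide activation, which needs no external base because the liberated imidazole neutralises the amine hydrochloride, so the acidic diarylmethine hydrogen never meets a strong base.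

Step 3
Reactants: 5 rac-2-[3,4-bis(benzyloxy)phenyl]-N-methoxy-2-(4-methoxyphenyl)-N-methylacetamide; 6 ethynylmagnesium bromide
Product: 8 rac-1-[3,4-bis(benzyloxy)phenyl]-1-(4-methoxyphenyl)but-3-yn-2-one, via bromomagnesium hemiaminal chelate 7 (not isolated)
Conditions: 6 (3 equiv, 0.5 M in THF), THF, 0 °C → rt; inverse quench into cold 1 M aq NaHSO4
Reagents that add atoms: ethynylmagnesium bromide 6, C#C[Mg]Br
Why: Weinreb ketone synthesis, in which the small acetylide adds only once because chelate 7 survives until the quench, any α-deprotonation by the weakly basic acetylide is reversible while addition is not, and the cold acidic inverse quench protonates the released N,O-dimethylhydroxylamine before it can add to the terminal ynone in an aza-Michael sense.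

Step 4
Reactants: 8 rac-1-[3,4-bis(benzyloxy)phenyl]-1-(4-methoxyphenyl)but-3-yn-2-one
Product: 10 6,7-bis(benzyloxy)-3-iodo-1-(4-methoxyphenyl)naphthalen-2-ol, via keto tautomer 9 (not isolated)
Conditions: ICl (1.1 equiv, slow addition), NaHCO3 (2 equiv), MeCN–CH2Cl2, −40 → 0 °C; aq Na2S2O3
Reagents that add atoms: iodine monochloride, ClI
Why: ICl polarises the triple bond as an iodonium complex whose positive character lies on the terminal β-carbon C4; C6' of ring A adds there while iodine is fixed on the α-carbon C3, the arenium ion loses its proton to bicarbonate to give enone 9, and the doubly benzylic C1–H then moves to oxygen to give naphthol 10. The closest known reaction type is the electrophilic iodocyclisation (iodoarylative benzannulation) of 1-aryl-3-alkyn-2-ones to 3-iodo-2-naphthols, applied here to a member with a terminal alkyne. Ring B closes in the 6-endo-dig mode with both alkyne carbons inside the new ring, whereas a 5-exo closure would require attack at the α-carbon against the polarity of the ynone. No stereocentre is created, and the single one of 8 (C1) disappears on aromatisation. The step needs reaction through C6' of ring A: this carbon is para to the 3'-benzyloxy group and unhindered, C2' is wedged between two substituents, the anisyl ortho carbons are only meta to OMe, and the anisyl ipso carbon could only close a crowded spiro five-membered ring next to the tertiary C1, a path that becomes irreversible only through halide-induced O-demethylation. Slow addition of about one equivalent of ICl in the cold limits nuclear iodination of the electron-rich rings, and bicarbonate removes HCl, which would otherwise add to the terminal ynone.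

Step 5
Reactants: 10 6,7-bis(benzyloxy)-3-iodo-1-(4-methoxyphenyl)naphthalen-2-ol
Product: 11 6,7-bis(benzyloxy)-3-iodo-1-(4-methoxyphenyl)naphthalen-2-yl trifluoromethanesulfonate
Conditions: Tf2O, pyridine, CH2Cl2, 0 °C
Reagents that add atoms: trifluoromethanesulfonic anhydride, O=S(=O)(OS(=O)(=O)C(F)(F)F)C(F)(F)F
Why: O-Sulfonylation (triflation) of the only nucleophilic site of 10 converts the C2 oxygen into a leaving group fit for oxidative addition and leaves the aryl iodide and the ethers untouched.

Step 6
Reactants: 11 6,7-bis(benzyloxy)-3-iodo-1-(4-methoxyphenyl)naphthalen-2-yl trifluoromethanesulfonate; 12 benzophenone imine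
Product: 14 6,7-bis(benzyloxy)-N2,N3-bis(diphenylmethylidene)-1-(4-methoxyphenyl)naphthalene-2,3-diamine, via mono-imine triflate 13 (not isolated)
Conditions: 12 (2.6 equiv), Pd2(dba)3 (5 mol %), rac-BINAP (12 mol %), Cs2CO3 (3 equiv), toluene, 105 °C
Reagents that add atoms: benzophenone imine 12, N=C(c1ccccc1)c1ccccc1
Why: Double Buchwald–Hartwig amination with an ammonia surrogate, in which zerovalent palladium inserts first into the C3–I bond (giving 13) and then into the C2–OTf bond, Cs2CO3 is mild enough to spare the sulfonate, and both the twofold coupling of ortho-dihaloarenes and the coupling of 1-aryl-2-naphthyl triflates with this imine are established reactions.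

Step 7
Reactants: 14 6,7-bis(benzyloxy)-N2,N3-bis(diphenylmethylidene)-1-(4-methoxyphenyl)naphthalene-2,3-diamine
Product: 16 N,N'-[6,7-bis(benzyloxy)-1-(4-methoxyphenyl)naphthalene-2,3-diyl]diformamide, via 2,3-diamine 15 (not isolated)
Conditions: 2 M aq HCl, THF, rt; evaporate under Ar; then preformed HCO2Ac (excess), iPr2NEt, THF, −10 → 0 °C
Reagents that add atoms: acetic formic anhydride, CC(=O)OC=O
Why: Acidic imine hydrolysis followed by N-formylation with a mixed anhydride, in which N-aryl benzophenone imines cleave quickly in wet acidic THF, the air-sensitive diamine stays protonated until it is acylated, and excess reagent at or below 0 °C should formylate both nitrogens faster than the mono-formamide can cyclodehydrate to a naphthimidazole.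

Step 8
Reactants: 16 N,N'-[6,7-bis(benzyloxy)-1-(4-methoxyphenyl)naphthalene-2,3-diyl]diformamide
Product: 17 melanocin E, N,N'-[6,7-dihydroxy-1-(4-methoxyphenyl)naphthalene-2,3-diyl]diformamide
Conditions: H2 (1 atm), 10% Pd/C, THF–MeOH, rt; filtration under Ar
Reagents that add atoms: none
Why: Catalytic hydrogenolysis of the two aryl benzyl ethers at atmospheric pressure leaves the methyl ether, both formamides and the naphthalene core intact, and inert work-up protects the free catechol from oxidation.

Compound list
1 | rac-4-methoxymandelic acid | COc1ccc(cc1)C(O)C(O)=O | starting material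
2 | 1,2-bis(benzyloxy)benzene | c1ccc(cc1)COc1ccccc1OCc1ccccc1 | starting material
3 | rac-2-[3,4-bis(benzyloxy)phenyl]-2-(4-methoxyphenyl)acetic acid | COc1ccc(cc1)C(C(O)=O)c1ccc(OCc2ccccc2)c(OCc2ccccc2)c1 | intermediate
4 | rac-2-[3,4-bis(benzyloxy)phenyl]-1-(imidazol-1-yl)-2-(4-methoxyphenyl)ethanone (acyl imidazolide) | COc1ccc(cc1)C(C(=O)n1ccnc1)c1ccc(OCc2ccccc2)c(OCc2ccccc2)c1 | intermediate (not isolated)
5 | rac-2-[3,4-bis(benzyloxy)phenyl]-N-methoxy-2-(4-methoxyphenyl)-N-methylacetamide | COc1ccc(cc1)C(C(=O)N(C)OC)c1ccc(OCc2ccccc2)c(OCc2ccccc2)c1 | intermediate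
6 | ethynylmagnesium bromide | C#C[Mg]Br | starting material
7 | bromomagnesium alkoxide of the tetrahedral N-methoxy-N-methyl hemiaminal adduct (chelate, stereoisomer mixture) | COc1ccc(cc1)C(c1ccc(OCc2ccccc2)c(OCc2ccccc2)c1)C(O[Mg]Br)(C#C)N(C)OC | intermediate (not isolated)
8 | rac-1-[3,4-bis(benzyloxy)phenyl]-1-(4-methoxyphenyl)but-3-yn-2-one | COc1ccc(cc1)C(C(=O)C#C)c1ccc(OCc2ccccc2)c(OCc2ccccc2)c1 | intermediate
9 | rac-6,7-bis(benzyloxy)-3-iodo-1-(4-methoxyphenyl)naphthalen-2(1H)-one (keto tautomer) | COc1ccc(cc1)C1C(=O)C(I)=Cc2cc(OCc3ccccc3)c(OCc3ccccc3)cc12 | intermediate (not isolated)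
10 | 6,7-bis(benzyloxy)-3-iodo-1-(4-methoxyphenyl)naphthalen-2-ol | COc1ccc(cc1)-c1c(O)c(I)cc2cc(OCc3ccccc3)c(OCc3ccccc3)cc12 | intermediate
11 | 6,7-bis(benzyloxy)-3-iodo-1-(4-methoxyphenyl)naphthalen-2-yl trifluoromethanesulfonate | COc1ccc(cc1)-c1c(OS(=O)(=O)C(F)(F)F)c(I)cc2cc(OCc3ccccc3)c(OCc3ccccc3)cc12 | intermediate
12 | benzophenone imine | N=C(c1ccccc1)c1ccccc1 | starting material
13 | 6,7-bis(benzyloxy)-3-[(diphenylmethylidene)amino]-1-(4-methoxyphenyl)naphthalen-2-yl trifluoromethanesulfonate | COc1ccc(cc1)-c1c(OS(=O)(=O)C(F)(F)F)c(N=C(c3ccccc3)c3ccccc3)cc2cc(OCc3ccccc3)c(OCc3ccccc3)cc12 | intermediate (not isolated)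
14 | 6,7-bis(benzyloxy)-N2,N3-bis(diphenylmethylidene)-1-(4-methoxyphenyl)naphthalene-2,3-diamine | COc1ccc(cc1)-c1c(N=C(c3ccccc3)c3ccccc3)c(N=C(c3ccccc3)c3ccccc3)cc2cc(OCc3ccccc3)c(OCc3ccccc3)cc12 | intermediate
15 | 6,7-bis(benzyloxy)-1-(4-methoxyphenyl)naphthalene-2,3-diamine (held as its bis-hydrochloride until formylation) | COc1ccc(cc1)-c1c(N)c(N)cc2cc(OCc3ccccc3)c(OCc3ccccc3)cc12 | intermediate (not isolated)
16 | N,N'-[6,7-bis(benzyloxy)-1-(4-methoxyphenyl)naphthalene-2,3-diyl]diformamide | COc1ccc(cc1)-c1c(NC=O)c(NC=O)cc2cc(OCc3ccccc3)c(OCc3ccccc3)cc12 | intermediate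
17 | melanocin E, N,N'-[6,7-dihydroxy-1-(4-methoxyphenyl)naphthalene-2,3-diyl]diformamide | COc1ccc(-c2c(NC=O)c(NC=O)cc3cc(O)c(O)cc23)cc1 | target

Total step count: 8. Longest linear sequence: 8 steps (from 1 or 2 to 17).

Steps most likely to fail

1. Step 4.
- **Risk:** The electron-poor terminal triple bond may be activated too slowly. Nuclear iodination of the alkoxyarenes, addition of iodine and chloride across the alkyne, halogenation at the enolisable C1, or ipso attack of the anisyl ring with loss of its methyl group could then overtake ring closure.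
- **Fallback (from 8, back at 10):** Ring closure and iodination are separated. A halide-free 6-endo hydroarylation of 8 (Ph3PAuNTf2, 5 mol %, CH2Cl2, rt) makes any ipso attack reversible and should give 6,7-bis(benzyloxy)-1-(4-methoxyphenyl)naphthalen-2-ol F1. Protection with MOMCl and iPr2NEt gives 6,7-bis(benzyloxy)-2-(methoxymethoxy)-1-(4-methoxyphenyl)naphthalene F2. Directed ortho-lithiation follows (n-BuLi, THF, −78 → 0 °C). It can only occur at C3 because C1 is blocked, exactly as in the 3,3'-functionalisation of MOM-protected 1,1'-bi-2-naphthol. An I2 quench gives 6,7-bis(benzyloxy)-3-iodo-2-(methoxymethoxy)-1-(4-methoxyphenyl)naphthalene F3, and HCl in MeOH–THF removes the acetal to return 10.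

2. Step 6.
- **Risk:** The reaction may stall after the first coupling, because the C2 sulfonate is flanked by the C1 aryl group and the newly installed bulky imine. Slow oxidative addition would let S–O cleavage of the triflate or hydrodehalogenation compete.
- **Fallback (from 11, back at 15):** The two C–N bonds are made separately, and the hindered one is moved to another nucleophile class. With one equivalent of 12 at about 70 °C only the C3–I bond should couple, so that 13 is isolated. Its triflate is then amidated with tert-butyl carbamate, which is much slimmer at nitrogen (Pd2(dba)3, tBuBrettPhos, K3PO4, t-BuOH, 100 °C). This gives tert-butyl N-{6,7-bis(benzyloxy)-3-[(diphenylmethylidene)amino]-1-(4-methoxyphenyl)naphthalen-2-yl}carbamate F4. HCl in wet dioxane removes the imine and the carbamate together and delivers 15 as its bis-hydrochloride, which enters the formylation half of step 7.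

3. Step 3.
- **Risk:** The hindered, α-acidic amide may enolise instead of undergoing addition. Base-induced fragmentation of the N–OMe unit and conjugate addition of the released amine to the ynone during the quench are further failure modes.
- **Fallback (from 5, back at 8):** The ketone oxidation level is reached by addition to an aldehyde and reoxidation, so no amine is present when the ynone is formed. Reduction of 5 with i-Bu2AlH (THF, −78 °C) gives rac-2-[3,4-bis(benzyloxy)phenyl]-2-(4-methoxyphenyl)acetaldehyde F5. Fast 1,2-addition of 6 (THF, −78 → 0 °C) gives 1-[3,4-bis(benzyloxy)phenyl]-1-(4-methoxyphenyl)but-3-yn-2-ol F6 as an inconsequential diastereomer mixture. Dess–Martin periodinane buffered with NaHCO3 in CH2Cl2 then oxidises F6 to 8.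

Further compounds
F1 | step 4 | 6,7-bis(benzyloxy)-1-(4-methoxyphenyl)naphthalen-2-ol | COc1ccc(cc1)-c1c(O)ccc2cc(OCc3ccccc3)c(OCc3ccccc3)cc12
F2 | step 4 | 6,7-bis(benzyloxy)-2-(methoxymethoxy)-1-(4-methoxyphenyl)naphthalene | COCOc1ccc2cc(OCc3ccccc3)c(OCc3ccccc3)cc2c1-c1ccc(OC)cc1
F3 | step 4 | 6,7-bis(benzyloxy)-3-iodo-2-(methoxymethoxy)-1-(4-methoxyphenyl)naphthalene | COCOc1c(I)cc2cc(OCc3ccccc3)c(OCc3ccccc3)cc2c1-c1ccc(OC)cc1
F4 | step 6 | tert-butyl N-{6,7-bis(benzyloxy)-3-[(diphenylmethylidene)amino]-1-(4-methoxyphenyl)naphthalen-2-yl}carbamate | COc1ccc(cc1)-c1c(NC(=O)OC(C)(C)C)c(N=C(c3ccccc3)c3ccccc3)cc2cc(OCc3ccccc3)c(OCc3ccccc3)cc12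
F5 | step 3 | rac-2-[3,4-bis(benzyloxy)phenyl]-2-(4-methoxyphenyl)acetaldehyde | COc1ccc(cc1)C(C=O)c1ccc(OCc2ccccc2)c(OCc2ccccc2)c1
F6 | step 3 | 1-[3,4-bis(benzyloxy)phenyl]-1-(4-methoxyphenyl)but-3-yn-2-ol (racemic, diastereomer mixture) | COc1ccc(cc1)C(C(O)C#C)c1ccc(OCc2ccccc2)c(OCc2ccccc2)c1
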